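**Retrosynthetic overview**
- Feature used: ring B carries four contiguous oxygens on C6' (OMe), C1' (O-ring A), C2' (OH) and C3' (OMe), with C3'/C6' para, H on C4' and prenyl on C5'. This is the pattern of a hydroquinone grown from a squarate.
- Endgame: the C2'-O and ring A hydroxyls are unmasked last, and the C3'/C6' methyl ethers come from a ring B hydroquinone.
- Key disconnection: ring B is opened across C5'–C6' to a 4-alkenyl-4-hydroxycyclobutenone whose squarate carbons (future C1', C2') already hold the aryloxy and 4-methoxybenzyloxy groups.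
- The cyclobutenone comes from 1,2-addition of (E)-1-lithio-5-methylhexa-1,4-diene (from prenyl bromide and an ethynyl Grignard reagent) to a mixed aryl/4-methoxybenzyl squarate (from squaryl dichloride, 4-methoxybenzyl alcohol and bis-MOM ring A phenol).
- Ring order: ring A and the four-membered ring are bought; ring B is the only ring formed (step 8).

Key step: step 8

Remark: ring A is the benzoate ring; ring B is numbered C1' (diaryl ether carbon), C2' (OH), C3' (OMe), C4' (H), C5' (prenyl), C6' (OMe). The target has no stereocentre and no stereogenic alkene.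

**Step 1**
Reactants: 1 methyl 2,4,6-trihydroxybenzoate
Product: 2 methyl 2-hydroxy-4,6-bis(methoxymethoxy)benzoate
Conditions: MOMCl (2.1 equiv), i-Pr2NEt, CH2Cl2, 0 °C to rt
Reagents that add atoms: chloromethyl methyl ether, COCCl
Why: Williamson-type O-alkylation in which the 4-OH and one ortho OH react, while the last ortho hydroxyl, hydrogen-bonded to the ester carbonyl, is the least nucleophilic and should stay free with 2.1 equiv of MOMCl.

**Step 2**
Reactants: 3 squaric acid
Product: 4 squaryl dichloride (3,4-dichlorocyclobut-3-ene-1,2-dione)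
Conditions: (COCl)2 (2.2 equiv), DMF (cat.), CH2Cl2, rt to 40 °C
Reagents that add atoms: oxalyl chloride, O=C(Cl)C(=O)Cl
Why: DMF-catalysed (Vilsmeier-type) conversion of the two vinylogous acid hydroxyls into chlorides, the standard preparation of squaryl dichloride.

**Step 3**
Reactants: 4 squaryl dichloride; 5 4-methoxybenzyl alcohol
Product: 6 3-chloro-4-(4-methoxybenzyloxy)cyclobut-3-ene-1,2-dione
Conditions: 5 (1.0 equiv), i-Pr2NEt (1.0 equiv), CH2Cl2, −78 to −20 °C; filtered, concentrated cold, used at once
Reagents that add atoms: none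
Why: Addition–elimination at a vinylogous acid chloride; the first alkoxy group donates into the dione and makes the remaining C–Cl less electrophilic, so one equivalent of alcohol at low temperature with a hindered base should stop at the mono-ester chloride.

**Step 4**
Reactants: 2 methyl 2-hydroxy-4,6-bis(methoxymethoxy)benzoate; 6 3-chloro-4-(4-methoxybenzyloxy)cyclobut-3-ene-1,2-dione
Product: 8 methyl 2-{[2-(4-methoxybenzyloxy)-3,4-dioxocyclobut-1-en-1-yl]oxy}-4,6-bis(methoxymethoxy)benzoate, via sodium aryloxide 7 (not isolated)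
Conditions: NaH (1.05 equiv), THF, 0 °C; then 6, THF, −78 to 0 °C
Reagents that add atoms: none
Why: Acyl-type (addition–elimination) substitution of the remaining vinylogous acid chloride by the pre-formed sodium phenoxide; chloride is a far better leaving group than 4-methoxybenzyloxide, so the two different squarate oxygens are placed without scrambling.

**Step 5**
Reactants: 9 prenyl bromide (1-bromo-3-methylbut-2-ene); 10 ethynylmagnesium bromide
Product: 11 5-methylhex-4-en-1-yne
Conditions: 10 (2 equiv, 0.5 M in THF), CuCl (5 mol%), THF, 0 °C to rt; product kept as a distilled solution (volatile)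
Reagents that add atoms: none
Why: CuCl-catalysed coupling of an alkynyl Grignard reagent with an allylic bromide, which for a prenyl halide should go at the unhindered primary carbon (SN2, not SN2') and keep the trisubstituted alkene, while excess Grignard reagent suppresses double allylation.

**Step 6**
Reactants: 11 5-methylhex-4-en-1-yne
Product: 13 (E)-1-iodo-5-methylhexa-1,4-diene, via alkenylzirconocene chloride 12 (not isolated)
Conditions: Cp2Zr(H)Cl (1.1 equiv), THF, rt; then I2, THF, 0 °C
Reagents that add atoms: iodine, II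
Why: Hydrozirconation is a syn addition that places zirconium on the terminal alkyne carbon and is much faster for the terminal alkyne than for the trisubstituted alkene, and iodinolysis of the C–Zr bond with retention should give the (E)-iodide.

**Step 7**
Reactants: 13 (E)-1-iodo-5-methylhexa-1,4-diene; 8 methyl 2-{[2-(4-methoxybenzyloxy)-3,4-dioxocyclobut-1-en-1-yl]oxy}-4,6-bis(methoxymethoxy)benzoate
Product: 16 methyl 2-({3-hydroxy-2-(4-methoxybenzyloxy)-3-[(1E)-5-methylhexa-1,4-dien-1-yl]-4-oxocyclobut-1-en-1-yl}oxy)-4,6-bis(methoxymethoxy)benzoate (racemic), via alkenyllithium 14 (not isolated), via lithium alkoxide 15 (not isolated)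
Conditions: 13, t-BuLi (2.0 equiv), Et2O, −78 °C; cannulated into 8, THF, −78 °C; aq. NH4Cl at −78 °C
Reagents that add atoms: none
Why: Lithium–iodine exchange with retention of the E geometry, then 1,2-addition of the alkenyllithium to a squarate diester at the carbonyl next to C–OPMB, which is the vinylogous ester of the weaker aryloxy donor (more electrophilic) and is also the less shielded one; the new carbinol centre is formed as a racemate and is erased in step 8.

**Step 8**
Reactants: 16 the racemic 4-alkenyl-4-hydroxycyclobutenone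
Product: 19 methyl 2-[3,6-dihydroxy-2-(4-methoxybenzyloxy)-5-(3-methylbut-2-en-1-yl)phenoxy]-4,6-bis(methoxymethoxy)benzoate, via dienylketene 17 (not isolated), via cyclohexa-2,4-dienone 18 (not isolated)
Conditions: degassed toluene (0.02 M), 110 °C, Ar (p-xylene, 138 °C if slow)
Reagents that add atoms: none
Why: On heating, the cyclobutenone σ bond between the carbonyl and carbinol carbons opens by a conrotatory 4π electrocyclic process in which the donor hydroxyl rotates outward, so dienylketene 17 forms with the alkenyl group cis to the ketene. A thermal disrotatory 6π electrocyclisation then joins the ketene carbon (future C6') to the alkene terminus (future C5'), closing ring B as a six-membered ring in cyclohexa-2,4-dienone 18, and enolisation of the C5' hydrogen gives the aromatic hydroquinone 19. This is the established thermal ring expansion of squarate-derived 4-alkenyl-4-hydroxycyclobutenones to polysubstituted hydroquinones (the alkenyl counterpart of the Moore rearrangement). The only new stereocentre, sp3 C5' of 18, is transient and racemic and is lost on aromatisation, as is the carbinol centre of 16. The step needs outward rotation of the hydroxyl, which is the normal torquoselectivity for a donor on the carbinol carbon, and an unhindered alkene terminus, which the E geometry from step 6 provides. The squarate carbons bearing the aryloxy and 4-methoxybenzyloxy groups become C1' and C2' unchanged, and the two new hydroxyls sit on C6' and C3', para to each other.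

**Step 9**
Reactants: 19 the ring B hydroquinone
Product: 20 methyl 2-[3,6-dimethoxy-2-(4-methoxybenzyloxy)-5-(3-methylbut-2-en-1-yl)phenoxy]-4,6-bis(methoxymethoxy)benzoate
Conditions: Me2SO4 (4 equiv), K2CO3, acetone, 56 °C, Ar (crude 19 used directly)
Reagents that add atoms: dimethyl sulfate, COS(=O)(=O)OC
Why: Williamson methylation of both phenoxides, run under argon straight after step 8 because the hydroquinone is air-sensitive; MOM, 4-methoxybenzyl and ester groups are inert to K2CO3.

**Step 10**
Reactants: 20 the fully protected diaryl ether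
Product: 21 methyl 2,4-dihydroxy-6-[2-hydroxy-3,6-dimethoxy-5-(3-methylbut-2-en-1-yl)phenoxy]benzoate
Conditions: HCl (2 M in MeOH), 45 °C
Reagents that add atoms: none
Why: Acid-catalysed acetal exchange should remove both MOM ethers as dimethoxymethane and SN1 solvolysis the 4-methoxybenzyl ether with methanol trapping the benzylic cation; the prenyl group has no ortho hydroxyl (C6' is OMe), so chroman formation is excluded, and methanol cannot transesterify the methyl ester.

**Compound list**
1 | methyl 2,4,6-trihydroxybenzoate | COC(=O)c1c(O)cc(O)cc1O | starting material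
2 | methyl 2-hydroxy-4,6-bis(methoxymethoxy)benzoate | COC(=O)c1c(O)cc(OCOC)cc1OCOC | intermediate
3 | squaric acid | OC1=C(O)C(=O)C1=O | starting material
4 | squaryl dichloride | ClC1=C(Cl)C(=O)C1=O | intermediate
5 | 4-methoxybenzyl alcohol | COc1ccc(CO)cc1 | starting material
6 | 3-chloro-4-(4-methoxybenzyloxy)cyclobut-3-ene-1,2-dione | COc1ccc(COC2=C(Cl)C(=O)C2=O)cc1 | intermediate
7 | sodium 2-(methoxycarbonyl)-3,5-bis(methoxymethoxy)phenoxide | [Na+].COC(=O)c1c([O-])cc(OCOC)cc1OCOC | intermediate
8 | methyl 2-{[2-(4-methoxybenzyloxy)-3,4-dioxocyclobut-1-en-1-yl]oxy}-4,6-bis(methoxymethoxy)benzoate | COC(=O)c1c(OCOC)cc(OCOC)cc1OC1=C(OCc2ccc(OC)cc2)C(=O)C1=O | intermediate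
9 | prenyl bromide | CC(C)=CCBr | starting material
10 | ethynylmagnesium bromide | C#C[Mg]Br | starting material
11 | 5-methylhex-4-en-1-yne | C#CCC=C(C)C | intermediate
12 | chloro[(1E)-5-methylhexa-1,4-dien-1-yl]zirconocene (cyclopentadienyl rings drawn σ-bonded) | CC(C)=CC/C=C/[Zr](Cl)(C1C=CC=C1)C1C=CC=C1 | intermediate
13 | (E)-1-iodo-5-methylhexa-1,4-diene | CC(C)=CC/C=C/I | intermediate
14 | [(1E)-5-methylhexa-1,4-dien-1-yl]lithium | [Li]/C=C/CC=C(C)C | intermediate
15 | lithium alkoxide of 16 (racemic) | [Li+].COC(=O)c1c(OCOC)cc(OCOC)cc1OC1=C(OCc2ccc(OC)cc2)C([O-])(/C=C/CC=C(C)C)C1=O | intermediate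
16 | methyl 2-({3-hydroxy-2-(4-methoxybenzyloxy)-3-[(1E)-5-methylhexa-1,4-dien-1-yl]-4-oxocyclobut-1-en-1-yl}oxy)-4,6-bis(methoxymethoxy)benzoate (racemic) | COC(=O)c1c(OCOC)cc(OCOC)cc1OC1=C(OCc2ccc(OC)cc2)C(O)(/C=C/CC=C(C)C)C1=O | intermediate
17 | methyl 2-{[(3Z,5E)-4-hydroxy-3-(4-methoxybenzyloxy)-9-methyl-1-oxodeca-1,3,5,8-tetraen-2-yl]oxy}-4,6-bis(methoxymethoxy)benzoate (dienylketene) | COC(=O)c1c(OCOC)cc(OCOC)cc1OC(=C=O)/C(OCc1ccc(OC)cc1)=C(/O)\C=C\CC=C(C)C | intermediate
18 | methyl 2-{[3-hydroxy-2-(4-methoxybenzyloxy)-5-(3-methylbut-2-en-1-yl)-6-oxocyclohexa-1,3-dien-1-yl]oxy}-4,6-bis(methoxymethoxy)benzoate (racemic) | COC(=O)c1c(OCOC)cc(OCOC)cc1OC1=C(OCc2ccc(OC)cc2)C(O)=CC(CC=C(C)C)C1=O | intermediate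
19 | methyl 2-[3,6-dihydroxy-2-(4-methoxybenzyloxy)-5-(3-methylbut-2-en-1-yl)phenoxy]-4,6-bis(methoxymethoxy)benzoate | COC(=O)c1c(OCOC)cc(OCOC)cc1Oc1c(OCc2ccc(OC)cc2)c(O)cc(CC=C(C)C)c1O | intermediate
20 | methyl 2-[3,6-dimethoxy-2-(4-methoxybenzyloxy)-5-(3-methylbut-2-en-1-yl)phenoxy]-4,6-bis(methoxymethoxy)benzoate | COC(=O)c1c(OCOC)cc(OCOC)cc1Oc1c(OCc2ccc(OC)cc2)c(OC)cc(CC=C(C)C)c1OC | intermediate
21 | methyl 2,4-dihydroxy-6-[2-hydroxy-3,6-dimethoxy-5-(3-methylbut-2-en-1-yl)phenoxy]benzoate | COC(=O)c1c(O)cc(O)cc1Oc1c(O)c(OC)cc(CC=C(C)C)c1OC | target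

**Totals**
Total step count: 10. Longest linear sequence: 7 steps (steps 2, 3, 4, 7, 8, 9, 10, from squaric acid).

**Steps most likely to fail**

1. Step 7. The alkenyllithium may fail to discriminate between the two squarate carbonyls, or may displace the aryloxide by conjugate addition–elimination instead of adding to a carbonyl. The fallback sets out from 4 and 7 and returns at 16. Squaryl dichloride 4 is treated with two equivalents of sodium aryloxide 7 (THF, −78 to 0 °C) to give the symmetrical bis(aryl) squarate F1, whose two carbonyls are equivalent. Addition of 14 at −78 °C should give lithium alkoxide F2 and, after NH4Cl quench, the 2,3-bis(aryloxy)-4-hydroxycyclobutenone F3. 4-Methoxybenzyl alcohol 5 with catalytic Et3N in CH2Cl2 (0 °C to rt) should then exchange only the aryloxy group on the β-carbon of the enone, the one site open to conjugate addition–elimination. This gives 16 with the regiochemistry fixed by mechanism and releases 2 for re-use.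

2. Step 8. The 6π closure of 17 may lose to attack of the hydroxyl on the ketene (butenolide formation), or the electron-rich hydroquinone may be oxidised and degraded during isolation. The fallback sets out from 11 and 8 and returns at 19. Enyne 11 is deprotonated with n-BuLi (THF, −78 °C) to the lithium acetylide F4, which adds to 8 at the same carbonyl to give lithium alkoxide F5 and, after quench, the 4-alkynyl-4-hydroxycyclobutenone F6. Thermolysis in toluene should give the air-stable benzoquinone F7 by ring opening, diradical closure and hydrogen transfer from the hydroxyl (Moore rearrangement). Reduction with Na2S2O4 (Et2O/water) gives 19 in solution, which is methylated at once as in step 9.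

3. Step 3. A second alcoholysis to the bis(4-methoxybenzyl) squarate may compete, and chloride may cleave the labile benzylic ester of 6 during handling. The fallback sets out from 4 and 7 and returns at 8, with the order of substitution reversed. One equivalent of 7 is added slowly to a slight excess of 4 (THF, −78 °C) to give the aryl chloro squarate F8, which carries no benzylic ester. Then 5 and i-Pr2NEt (CH2Cl2, −40 to 0 °C) should displace chloride, the better leaving group than the aryloxide, to give 8.

**Further compounds**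
F1 | step 7 | dimethyl 2,2'-[(3,4-dioxocyclobut-1-ene-1,2-diyl)bis(oxy)]bis[4,6-bis(methoxymethoxy)benzoate] | COC(=O)c1c(OCOC)cc(OCOC)cc1OC1=C(Oc2cc(OCOC)cc(OCOC)c2C(=O)OC)C(=O)C1=O
F2 | step 7 | lithium alkoxide of F3 (racemic) | [Li+].COC(=O)c1c(OCOC)cc(OCOC)cc1OC1=C(Oc2cc(OCOC)cc(OCOC)c2C(=O)OC)C([O-])(/C=C/CC=C(C)C)C1=O
F3 | step 7 | 2,3-bis{[2-(methoxycarbonyl)-3,5-bis(methoxymethoxy)phenyl]oxy}-4-hydroxy-4-[(1E)-5-methylhexa-1,4-dien-1-yl]cyclobut-2-en-1-one (racemic) | COC(=O)c1c(OCOC)cc(OCOC)cc1OC1=C(Oc2cc(OCOC)cc(OCOC)c2C(=O)OC)C(O)(/C=C/CC=C(C)C)C1=O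
F4 | step 8 | (5-methylhex-4-en-1-yn-1-yl)lithium | [Li]C#CCC=C(C)C
F5 | step 8 | lithium alkoxide of F6 (racemic) | [Li+].COC(=O)c1c(OCOC)cc(OCOC)cc1OC1=C(OCc2ccc(OC)cc2)C([O-])(C#CCC=C(C)C)C1=O
F6 | step 8 | methyl 2-{[3-hydroxy-2-(4-methoxybenzyloxy)-3-(5-methylhex-4-en-1-yn-1-yl)-4-oxocyclobut-1-en-1-yl]oxy}-4,6-bis(methoxymethoxy)benzoate (racemic) | COC(=O)c1c(OCOC)cc(OCOC)cc1OC1=C(OCc2ccc(OC)cc2)C(O)(C#CCC=C(C)C)C1=O
F7 | step 8 | methyl 2-{[2-(4-methoxybenzyloxy)-5-(3-methylbut-2-en-1-yl)-3,6-dioxocyclohexa-1,4-dien-1-yl]oxy}-4,6-bis(methoxymethoxy)benzoate | COC(=O)c1c(OCOC)cc(OCOC)cc1OC1=C(OCc2ccc(OC)cc2)C(=O)C=C(CC=C(C)C)C1=O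
F8 | step 3 | methyl 2-[(2-chloro-3,4-dioxocyclobut-1-en-1-yl)oxy]-4,6-bis(methoxymethoxy)benzoate | COC(=O)c1c(OCOC)cc(OCOC)cc1OC1=C(Cl)C(=O)C1=O
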